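**Retrosynthetic overview**

1. Target ⇐ protected macrolactone, by late esterification of the C8 hydroxyl and one-pot removal of the C15 silyl ether and the C14 acetal.
2. Ring order: the ten-membered carbocycle is closed first, by a chromium-catalysed intramolecular allyl bromide–aldehyde coupling (C6–C7); the trans-fused α-methylene-γ-lactone closes directly afterwards in the same operation.
3. Seco bromo-enal ⇐ C8–C9 bond by chirality-transferring allylboration of a γ-oxo enoate with an α-substituted allylboronate (sets C8 and the ring-cis C1=C10 alkene).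
4. Allylboronate ⇐ sparteine-mediated lithiation–borylation of a C1–C6 carbamate with an alkenyl boronate (C9, C10, C14); carbamate ⇐ palladium-catalysed Negishi coupling (C3–C4) on a butynediol-derived vinyl iodide (sets the ring-cis C4=C5 alkene).
5. γ-Oxo enoate (C7, C8, C11–C13) ⇐ Morita–Baylis–Hillman adduct of 2,2-dimethoxyacetaldehyde and methyl acrylate.

Assumption: atom labels C1–C15 follow germacrane numbering of the target (C6 lactone carbinol, C7 ring-fusion CH, C8 ester carbinol, C14 aldehyde carbon, C15 hydroxymethyl carbon), and the (S,S) enantiomer of ligand L1 in step 18 is taken as the one that directs addition to the Si face of the C6 aldehyde (otherwise its mirror image is used).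

**Route**

Step 1
Reactants: 1 but-2-yne-1,4-diol
Product: 2 4-[(tert-butyldiphenylsilyl)oxy]but-2-yn-1-ol
Conditions: NaH (1.0 equiv), THF, 0 °C; then TBDPSCl (1.0 equiv), rt
Reagents that add atoms: tert-butyl(chloro)diphenylsilane, CC(C)(C)[Si](Cl)(c1ccccc1)c1ccccc1
Why: Monosilylation of a symmetrical diol through its poorly soluble monosodium alkoxide stops after one O-silylation.

Step 2
Reactants: 2 4-[(tert-butyldiphenylsilyl)oxy]but-2-yn-1-ol
Product: 3 (Z)-4-[(tert-butyldiphenylsilyl)oxy]-3-iodobut-2-en-1-ol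
Conditions: NaAlH2(OCH2CH2OMe)2 (Red-Al), THF, 0 °C; then I2, −78 → 0 °C
Reagents that add atoms: iodine, II
Why: Hydroxyl-directed trans-hydroalumination puts H on C5 and Al on C4 on opposite faces, and iodinolysis with retention gives the vinyl iodide with C15 trans to C6, which is the ring-cis geometry of C4=C5.

Step 3
Reactants: 3 (Z)-4-[(tert-butyldiphenylsilyl)oxy]-3-iodobut-2-en-1-ol
Product: 4 (Z)-1-[(tert-butyldiphenylsilyl)oxy]-2-iodo-4-[(triethylsilyl)oxy]but-2-ene
Conditions: TESCl, imidazole, CH2Cl2, 0 °C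
Reagents that add atoms: chlorotriethylsilane, CC[Si](Cl)(CC)CC
Why: Standard silylation of the primary allylic alcohol gives a C6 silyl ether that can later be removed selectively beside TBS and TBDPS ethers.

Step 4
Reactants: 5 3-chloropropan-1-ol
Product: 6 3-chloropropyl N,N-diisopropylcarbamate
Conditions: iPr2NCOCl, Et3N, CH2Cl2, reflux
Reagents that add atoms: N,N-diisopropylcarbamoyl chloride, CC(C)N(C(C)C)C(Cl)=O
Why: O-Carbamoylation installs the Hoppe directing and leaving group on the future C1 oxygen.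

Step 5
Reactants: 6 3-chloropropyl N,N-diisopropylcarbamate
Product: 7 3-iodopropyl N,N-diisopropylcarbamate
Conditions: NaI, acetone, reflux
Reagents that add atoms: sodium iodide, [Na+].[I-]
Why: Finkelstein halide exchange is driven by precipitation of NaCl and gives the iodide needed for zinc insertion.

Step 6
Reactants: 7 3-iodopropyl N,N-diisopropylcarbamate; 4 (Z)-1-[(tert-butyldiphenylsilyl)oxy]-2-iodo-4-[(triethylsilyl)oxy]but-2-ene
Product: 9 (E)-4-{[(tert-butyldiphenylsilyl)oxy]methyl}-6-[(triethylsilyl)oxy]hex-4-en-1-yl N,N-diisopropylcarbamate, via alkylzinc iodide 8 (not isolated)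
Conditions: Zn dust, LiCl, THF, 40 °C; then 4, Pd(OAc)2 (2 mol%), SPhos (4 mol%), THF, rt
Reagents that add atoms: none
Why: The γ-oxygenated alkylzinc cannot β-eliminate, and the palladium-catalysed Negishi sp3–sp2 cross-coupling forms C3–C4 with retention of the alkene geometry.

Step 7
Reactants: 10 2-vinyl-1,3-dioxolane
Product: 11 2-(1,2-dibromoethyl)-1,3-dioxolane (racemic)
Conditions: Br2, CH2Cl2, −78 → 0 °C
Reagents that add atoms: bromine, BrBr
Why: Electrophilic anti addition of bromine to the terminal alkene is clean beside the acetal.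

Step 8
Reactants: 11 2-(1,2-dibromoethyl)-1,3-dioxolane
Product: 12 2-(1-bromovinyl)-1,3-dioxolane
Conditions: KOtBu, THF, 0 °C
Reagents that add atoms: none
Why: E2 dehydrobromination removes the more acidic C–H next to bromine and the acetal together with the terminal bromide, giving the 1-bromovinyl acetal.

Step 9
Reactants: 12 2-(1-bromovinyl)-1,3-dioxolane
Product: 13 2-[1-(1,3-dioxolan-2-yl)vinyl]-4,4,5,5-tetramethyl-1,3,2-dioxaborolane
Conditions: B2pin2, PdCl2(PPh3)2 (3 mol%), PPh3 (6 mol%), KOPh, toluene, 50 °C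
Reagents that add atoms: bis(pinacolato)diboron, CC1(C)OB(OC1(C)C)B1OC(C)(C)C(C)(C)O1
Why: Miyaura borylation of an alkenyl bromide with the weak base KOPh gives the alkenyl boronate without Suzuki homocoupling.

Step 10
Reactants: 14 2,2-dimethoxyacetaldehyde; 15 methyl acrylate
Product: 16 methyl 3-hydroxy-4,4-dimethoxy-2-methylenebutanoate (racemic)
Conditions: DABCO (0.5 equiv), 1,4-dioxane/H2O, rt
Reagents that add atoms: none
Why: Morita–Baylis–Hillman reaction of an electrophilic α-alkoxy aldehyde is accelerated in aqueous medium, and the new carbinol centre is erased in step 11.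

Step 11
Reactants: 16 methyl 3-hydroxy-4,4-dimethoxy-2-methylenebutanoate
Product: 17 methyl (Z)-2-(bromomethyl)-4,4-dimethoxybut-2-enoate
Conditions: NBS, Me2S, CH2Cl2, 0 °C → rt
Reagents that add atoms: N-bromosuccinimide, O=C1CCC(=O)N1Br
Why: Corey–Kim-type activation of the hydroxyl and SN2′ attack of bromide give the thermodynamically favoured trisubstituted allylic bromide (acetal carbon trans to the ester) under non-acidic conditions that spare the acetal.

Step 12
Reactants: 17 methyl (Z)-2-(bromomethyl)-4,4-dimethoxybut-2-enoate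
Product: 18 methyl (Z)-2-(bromomethyl)-4-oxobut-2-enoate
Conditions: TFA/H2O (9:1), CH2Cl2, 0 °C; used without storage
Reagents that add atoms: water, O
Why: Acid-catalysed acetal hydrolysis frees the C8 aldehyde while the fumarate-like alkene geometry (CHO trans to CO2Me) is retained.

Step 13
Reactants: 9 (E)-4-{[(tert-butyldiphenylsilyl)oxy]methyl}-6-[(triethylsilyl)oxy]hex-4-en-1-yl N,N-diisopropylcarbamate; 13 2-[1-(1,3-dioxolan-2-yl)vinyl]-4,4,5,5-tetramethyl-1,3,2-dioxaborolane
Product: 21 2-[(3R,6E)-6-{[(tert-butyldiphenylsilyl)oxy]methyl}-2-(1,3-dioxolan-2-yl)-8-[(triethylsilyl)oxy]octa-1,6-dien-3-yl]-4,4,5,5-tetramethyl-1,3,2-dioxaborolane, via lithiated carbamate 19 (not isolated), via boronate complex 20 (not isolated)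
Conditions: s-BuLi, (−)-sparteine, Et2O, −78 °C, 5 h; then 13, −78 °C; then MgBr2·OEt2, reflux
Reagents that add atoms: none
Why: Hoppe–Aggarwal lithiation–borylation, in which (−)-sparteine-directed removal of the pro-S hydrogen gives the (S)-lithiated carbamate, borylation occurs with retention and the 1,2-alkenyl shift with inversion, so the boron-bearing carbon (C1) is set as R.

Step 14
Reactants: 21 (R)-α-substituted allylboronate; 18 methyl (Z)-2-(bromomethyl)-4-oxobut-2-enoate
Product: 23 methyl (2Z,4R,6E,10E)-2-(bromomethyl)-10-{[(tert-butyldiphenylsilyl)oxy]methyl}-6-(1,3-dioxolan-2-yl)-4-hydroxy-12-[(triethylsilyl)oxy]dodeca-2,6,10-trienoate, via pinacol borate ester 22 (not isolated)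
Conditions: toluene, 40 °C; then H2O, SiO2
Reagents that add atoms: none
Why: Allylboration through a chair transition state in which 1,2-allylic strain with the dioxolanyl group forces the C1 substituent axial, so the C–B chirality is transferred to C8 (R) and the new C1=C10 alkene has C2 cis to C9 (ring-cis).

Step 15
Reactants: 23 seco hydroxy bromo ester
Product: 24 methyl (2Z,4R,6E,10E)-2-(bromomethyl)-4-[(tert-butyldimethylsilyl)oxy]-10-{[(tert-butyldiphenylsilyl)oxy]methyl}-6-(1,3-dioxolan-2-yl)-12-[(triethylsilyl)oxy]dodeca-2,6,10-trienoate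
Conditions: TBSOTf (1.1 equiv), 2,6-lutidine, CH2Cl2, −78 °C
Reagents that add atoms: tert-butyldimethylsilyl trifluoromethanesulfonate, CC(C)(C)[Si](C)(C)OS(=O)(=O)C(F)(F)F
Why: Silyl triflate with a hindered base protects the C8 hydroxyl without touching the allylic bromide; a C8 silyl ether is a poor leaving group for the later allyl-metal stage and later forces lactonisation onto O6.

Step 16
Reactants: 24 C8 silyl ether
Product: 25 methyl (2Z,4R,6E,10E)-2-(bromomethyl)-4-[(tert-butyldimethylsilyl)oxy]-10-{[(tert-butyldiphenylsilyl)oxy]methyl}-6-(1,3-dioxolan-2-yl)-12-hydroxydodeca-2,6,10-trienoate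
Conditions: PPTS (0.2 equiv), MeOH/CH2Cl2 (1:4), 0 °C
Reagents that add atoms: none
Why: Mild acid-catalysed methanolysis removes the primary triethylsilyl ether much faster than the secondary TBS ether, the TBDPS ether or the dioxolane.

Step 17
Reactants: 25 C6 allylic alcohol
Product: 26 methyl (2Z,4R,6E,10E)-2-(bromomethyl)-4-[(tert-butyldimethylsilyl)oxy]-10-{[(tert-butyldiphenylsilyl)oxy]methyl}-6-(1,3-dioxolan-2-yl)-12-oxododeca-2,6,10-trienoate
Conditions: TEMPO (10 mol%), PhI(OAc)2, CH2Cl2, rt
Reagents that add atoms: none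
Why: Oxoammonium (TEMPO/PhI(OAc)2) oxidation converts the primary allylic alcohol to the enal under neutral conditions without alkene isomerisation or reaction of the allylic bromide.

Step 18
Reactants: 26 seco bromo-enal
Product: 28 8-O-TBS 15-O-TBDPS 14-(ethylene acetal) protected macrolactone (ten-membered ring with trans-fused α-methylene-γ-lactone; stereocentres C6 C7 C8 as in 32), via trimethylsilyl ether 27 (not isolated)
Conditions: CrCl2 (20 mol%), (S,S)-L1 (22 mol%), iPr2NEt (40 mol%), Mn powder (3 equiv), TMSCl (2 equiv), THF, rt, syringe-pump addition of 26 over 12 h (final 2 mM); then aq. citric acid; PPTS, CH2Cl2, rt [L1 = 3,6-di-tert-butyl-1,8-bis(4-isopropyl-4,5-dihydrooxazol-2-yl)-9H-carbazole]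
Reagents that add atoms: none
Why: Proposed new method: a catalytic, ligand-controlled macrocyclising Nozaki–Hiyama allylation in which Mn regenerates divalent chromium, two such centres reduce the allylic bromide to an allyl species of trivalent chromium carrying L1, this adds through its γ-carbon C7 to the tethered C6 aldehyde in a six-membered chair transition state, and TMSCl silylates the chromium alkoxide to release the catalyst; the bulky tridentate ligand is expected to expose the Si face of the aldehyde (C6 R) and to disfavour an axial C8 substituent so that the anti adduct (C7 R, 6,7-trans lactone after acid-promoted lactonisation) forms, while slow addition keeps the substrate dilute; the closest known reactions are the stoichiometric CrCl2 Barbier macrocyclisation of ω-formyl 2-(bromomethyl)alkenoates to germacranolide rings and the intermolecular Mn/TMSCl-turnover asymmetric chromium-catalysed 2-(alkoxycarbonyl)allylation of aldehydes.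

Step 19
Reactants: 28 protected macrolactone
Product: 29 8-hydroxy 15-O-TBDPS 14-(ethylene acetal) macrolactone (stereocentres as in 32)
Conditions: HF·pyridine, pyridine, THF, 0 °C → rt
Reagents that add atoms: none
Why: Buffered fluoride cleaves the secondary TBS ether faster than the primary TBDPS ether, and the acetal is inert under anhydrous conditions.

Step 20
Reactants: 29 C8 alcohol; 30 (S)-2-methylbutanoic acid
Product: 31 8-O-[(S)-2-methylbutanoyl] 15-O-TBDPS 14-(ethylene acetal) macrolactone (stereocentres as in 32)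
Conditions: DIC, DMAP (0.1 equiv), CH2Cl2, 0 °C → rt
Reagents that add atoms: none
Why: Steglich esterification acylates the secondary alcohol under mild conditions that do not epimerise the α-stereocentre of the acid or open the lactone.

Step 21
Reactants: 31 protected ester
Product: 32 target CNP0168859.6, (6R,7R,8R)-15-hydroxy-14-oxo-8-[(2S)-2-methylbutanoyloxy]germacra-1(10),4,11(13)-trien-12,6-olide with both ring alkenes cis within the ring
Conditions: HF·pyridine, THF, 0 °C → rt; then 1 M aq. HCl, rt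
Reagents that add atoms: water, O
Why: Fluoride removes the TBDPS ether and dilute aqueous acid hydrolyses the allylic dioxolane to the conjugated aldehyde, conditions that the lactone, the ester and the stereocentres tolerate.

**Compound list**

1 | but-2-yne-1,4-diol | OCC#CCO | starting material
2 | 4-[(tert-butyldiphenylsilyl)oxy]but-2-yn-1-ol | OCC#CCO[Si](c1ccccc1)(c1ccccc1)C(C)(C)C | intermediate
3 | (Z)-4-[(tert-butyldiphenylsilyl)oxy]-3-iodobut-2-en-1-ol | OC/C=C(I)/CO[Si](c1ccccc1)(c1ccccc1)C(C)(C)C | intermediate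
4 | (Z)-1-[(tert-butyldiphenylsilyl)oxy]-2-iodo-4-[(triethylsilyl)oxy]but-2-ene | CC[Si](CC)(CC)OC/C=C(I)/CO[Si](c1ccccc1)(c1ccccc1)C(C)(C)C | intermediate
5 | 3-chloropropan-1-ol | OCCCCl | starting material
6 | 3-chloropropyl N,N-diisopropylcarbamate | CC(C)N(C(C)C)C(=O)OCCCCl | intermediate
7 | 3-iodopropyl N,N-diisopropylcarbamate | CC(C)N(C(C)C)C(=O)OCCCI | intermediate
8 | {3-[(diisopropylcarbamoyl)oxy]propyl}zinc iodide | CC(C)N(C(C)C)C(=O)OCCC[Zn]I | intermediate
9 | (E)-4-{[(tert-butyldiphenylsilyl)oxy]methyl}-6-[(triethylsilyl)oxy]hex-4-en-1-yl N,N-diisopropylcarbamate (C3 cis to C6) | CC(C)N(C(C)C)C(=O)OCCC/C(CO[Si](c1ccccc1)(c1ccccc1)C(C)(C)C)=C\CO[Si](CC)(CC)CC | intermediate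
10 | 2-vinyl-1,3-dioxolane | C=CC1OCCO1 | starting material
11 | 2-(1,2-dibromoethyl)-1,3-dioxolane (racemic) | BrCC(Br)C1OCCO1 | intermediate
12 | 2-(1-bromovinyl)-1,3-dioxolane | C=C(Br)C1OCCO1 | intermediate
13 | 2-[1-(1,3-dioxolan-2-yl)vinyl]-4,4,5,5-tetramethyl-1,3,2-dioxaborolane | C=C(B1OC(C)(C)C(C)(C)O1)C1OCCO1 | intermediate
14 | 2,2-dimethoxyacetaldehyde | COC(OC)C=O | starting material
15 | methyl acrylate | C=CC(=O)OC | starting material
16 | methyl 3-hydroxy-4,4-dimethoxy-2-methylenebutanoate (racemic) | COC(OC)C(O)C(=C)C(=O)OC | intermediate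
17 | methyl (Z)-2-(bromomethyl)-4,4-dimethoxybut-2-enoate | COC(OC)/C=C(\CBr)C(=O)OC | intermediate
18 | methyl (Z)-2-(bromomethyl)-4-oxobut-2-enoate | O=C/C=C(\CBr)C(=O)OC | intermediate
19 | (S)-1-lithio derivative of 9 at the carbamate-bearing carbon, (−)-sparteine complex | [Li][C@H](OC(=O)N(C(C)C)C(C)C)CC/C(CO[Si](c1ccccc1)(c1ccccc1)C(C)(C)C)=C\CO[Si](CC)(CC)CC | intermediate
20 | lithium boronate complex formed from 19 and 13 (boron bound to C1 with retention) | [Li+].C=C(C1OCCO1)[B-]1(OC(C)(C)C(C)(C)O1)[C@H](OC(=O)N(C(C)C)C(C)C)CC/C(CO[Si](c1ccccc1)(c1ccccc1)C(C)(C)C)=C\CO[Si](CC)(CC)CC | intermediate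
21 | 2-[(3R,6E)-6-{[(tert-butyldiphenylsilyl)oxy]methyl}-2-(1,3-dioxolan-2-yl)-8-[(triethylsilyl)oxy]octa-1,6-dien-3-yl]-4,4,5,5-tetramethyl-1,3,2-dioxaborolane | C=C(C1OCCO1)[C@H](B1OC(C)(C)C(C)(C)O1)CC/C(CO[Si](c1ccccc1)(c1ccccc1)C(C)(C)C)=C\CO[Si](CC)(CC)CC | intermediate
22 | pinacol borate ester of 23 (O4–Bpin) | COC(=O)/C(CBr)=C/[C@H](OB1OC(C)(C)C(C)(C)O1)C/C(C1OCCO1)=C\CC/C(CO[Si](c1ccccc1)(c1ccccc1)C(C)(C)C)=C\CO[Si](CC)(CC)CC | intermediate
23 | methyl (2Z,4R,6E,10E)-2-(bromomethyl)-10-{[(tert-butyldiphenylsilyl)oxy]methyl}-6-(1,3-dioxolan-2-yl)-4-hydroxy-12-[(triethylsilyl)oxy]dodeca-2,6,10-trienoate | COC(=O)/C(CBr)=C/[C@H](O)C/C(C1OCCO1)=C\CC/C(CO[Si](c1ccccc1)(c1ccccc1)C(C)(C)C)=C\CO[Si](CC)(CC)CC | intermediate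
24 | 4-O-TBS ether of 23 | COC(=O)/C(CBr)=C/[C@H](O[Si](C)(C)C(C)(C)C)C/C(C1OCCO1)=C\CC/C(CO[Si](c1ccccc1)(c1ccccc1)C(C)(C)C)=C\CO[Si](CC)(CC)CC | intermediate
25 | 12-hydroxy compound (triethylsilyl group of 24 removed) | COC(=O)/C(CBr)=C/[C@H](O[Si](C)(C)C(C)(C)C)C/C(C1OCCO1)=C\CC/C(CO[Si](c1ccccc1)(c1ccccc1)C(C)(C)C)=C\CO | intermediate
26 | 12-oxo compound (seco bromo-enal) | COC(=O)/C(CBr)=C/[C@H](O[Si](C)(C)C(C)(C)C)C/C(C1OCCO1)=C\CC/C(CO[Si](c1ccccc1)(c1ccccc1)C(C)(C)C)=C\C=O | intermediate
27 | ten-membered carbocycle, methyl 2-substituted acrylate with C6–OTMS and C8–OTBS (open form of 28) | C=C(C(=O)OC)[C@H]1[C@H](O[Si](C)(C)C)/C=C(/CO[Si](c2ccccc2)(c2ccccc2)C(C)(C)C)CC/C=C(/C2OCCO2)C[C@H]1O[Si](C)(C)C(C)(C)C | intermediate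
28 | 8-O-TBS 15-O-TBDPS 14-(ethylene acetal) macrolactone, 6,7-trans-fused, 8-O cis to the C7–C11 bond | C=C1C(=O)O[C@@H]2/C=C(/CO[Si](c3ccccc3)(c3ccccc3)C(C)(C)C)CC/C=C(/C3OCCO3)C[C@@H](O[Si](C)(C)C(C)(C)C)[C@@H]12 | intermediate
29 | 8-hydroxy 15-O-TBDPS 14-(ethylene acetal) macrolactone | C=C1C(=O)O[C@@H]2/C=C(/CO[Si](c3ccccc3)(c3ccccc3)C(C)(C)C)CC/C=C(/C3OCCO3)C[C@@H](O)[C@@H]12 | intermediate
30 | (S)-2-methylbutanoic acid | CC[C@H](C)C(=O)O | starting material
31 | 8-O-[(S)-2-methylbutanoyl] 15-O-TBDPS 14-(ethylene acetal) macrolactone | C=C1C(=O)O[C@@H]2/C=C(/CO[Si](c3ccccc3)(c3ccccc3)C(C)(C)C)CC/C=C(/C3OCCO3)C[C@@H](OC(=O)[C@@H](C)CC)[C@@H]12 | intermediate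
32 | CNP0168859.6, (6R,7R,8R)-15-hydroxy-14-oxo-8-[(2S)-2-methylbutanoyloxy]germacra-1(10),4,11(13)-trien-12,6-olide, both ring alkenes cis within the ring | C=C1C(=O)O[C@@H]2/C=C(/CO)CC/C=C(/C=O)C[C@@H](OC(=O)[C@@H](C)CC)[C@@H]12 | target

**Totals and risks**

Total step count: 21. Longest linear sequence: 13 steps (steps 1, 2, 3, 6, 13, 14, 15, 16, 17, 18, 19, 20, 21).

Steps most likely to fail:

Step 18 (the proposed catalytic macrocyclisation). Catalyst turnover at high dilution, the facial sense of the ligand and the anti preference are untested. The fallback sets out from 26 and comes back at 28. It uses the known stoichiometric, substrate-controlled CrCl2 Barbier macrocyclisation (CrCl2 in excess, THF/DMF, rt, 1 mM, then PPTS) that has closed germacranolide ten-membered rings. If this closure gives mainly the C6 epimer, the cis-fused 6-epi-macrolactone F1, the lactone is opened with LiOH in THF/H2O to hydroxy acid F2, and Mitsunobu lactonisation (PPh3, DIAD, toluene) inverts C6 and returns to 28.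

Step 13 (lithiation–borylation). Formation of the boronate complex from the hindered alkenyl boronate and its 1,2-shift may be sluggish in the presence of the diamine. The fallback sets out from 9 and comes back at 21. The sparteine-mediated deprotonation is quenched with Bu3SnCl to give the configurationally stable (S)-α-(tributylstannyl) carbamate F3, which is purified. Tin–lithium exchange with n-BuLi (Et2O, −78 °C, no diamine) then regenerates 19 cleanly, and this is borylated with 13 and rearranged with MgBr2·OEt2 at reflux to 21.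

Step 12 (acid hydrolysis to the sensitive γ-oxo enoate 18, which also feeds step 14). The fallback reaches 18 by oxidation instead of hydrolysis; it sets out from 15 and comes back at 18. Morita–Baylis–Hillman reaction of 15 with commercial 2-[(tert-butyldimethylsilyl)oxy]acetaldehyde gives methyl 4-[(tert-butyldimethylsilyl)oxy]-3-hydroxy-2-methylenebutanoate F4. NBS/Me2S converts it to methyl (Z)-2-(bromomethyl)-4-[(tert-butyldimethylsilyl)oxy]but-2-enoate F5. HF·pyridine removes the silyl group to give methyl (Z)-2-(bromomethyl)-4-hydroxybut-2-enoate F6, and MnO2 in CH2Cl2 oxidises the allylic alcohol under neutral conditions to 18, used directly as a solution in step 14.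

**Further compounds**

F1 | step 18 | 6-epi-macrolactone (C6 epimer of 28, cis-fused lactone) | C=C1C(=O)O[C@H]2/C=C(/CO[Si](c3ccccc3)(c3ccccc3)C(C)(C)C)CC/C=C(/C3OCCO3)C[C@@H](O[Si](C)(C)C(C)(C)C)[C@@H]12
F2 | step 18 | hydroxy acid (ring-opened F1: C6 hydroxyl and 2-substituted acrylic acid) | C=C(C(=O)O)[C@H]1[C@@H](O)/C=C(/CO[Si](c2ccccc2)(c2ccccc2)C(C)(C)C)CC/C=C(/C2OCCO2)C[C@H]1O[Si](C)(C)C(C)(C)C
F3 | step 13 | (S)-α-(tributylstannyl) carbamate derived from 9 | CCCC[Sn](CCCC)(CCCC)[C@H](OC(=O)N(C(C)C)C(C)C)CC/C(CO[Si](c1ccccc1)(c1ccccc1)C(C)(C)C)=C\CO[Si](CC)(CC)CC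
F4 | step 12 | methyl 4-[(tert-butyldimethylsilyl)oxy]-3-hydroxy-2-methylenebutanoate | C=C(C(=O)OC)C(O)CO[Si](C)(C)C(C)(C)C
F5 | step 12 | methyl (Z)-2-(bromomethyl)-4-[(tert-butyldimethylsilyl)oxy]but-2-enoate | COC(=O)/C(CBr)=C/CO[Si](C)(C)C(C)(C)C
F6 | step 12 | methyl (Z)-2-(bromomethyl)-4-hydroxybut-2-enoate | COC(=O)/C(CBr)=C/CO
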